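**Plan**
Locants: ring C1 (OH), C2 (side chain), C4 (OH), C6 (CH3); chain C1' (benzylic CH2) to C16'. The retrosynthesis cuts (a) three O–Si bonds, (b) C1'–C2' together with C3'–CH3, (c) C8'–C9', with C9'=C10' raised to an alkyne, and (d) C6'=C7'.
Enabling feature: C2'=C3' is an E trisubstituted alkene with H on C2' and CH3 on C3', and C2' is bonded to the benzylic carbon C1'. This is the imprint of syn CH3–Al addition to a terminal alkyne C2'≡C3' followed by capture of the C2'–Al bond by a benzylic halide. The ring is 2,6-dimethylhydroquinone in which one of two equivalent methyl groups carries the chain.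
Forward order: geraniol gives the C10 (S)-alkynol (C9'–C16'), and a silylpentynol gives the C8 allylic bromide (C2'–C8'). Acetylide allylation joins them, and trans reduction, alkyne unmasking and O-silylation follow. The ring is bought, silylated and monobrominated.
One-flask methylalumination and benzylation then joins chain and ring, and fluoride removes all three silyl groups. No ring is built.
Stereochemistry: C11' (S) comes from Sharpless epoxidation of geraniol, and its C–O bond is never broken afterwards. C6'=C7' E comes from a stabilised Wittig reaction, C9'=C10' E from directed trans-hydroalumination, and C2'=C3' E from syn carboalumination.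

Key step: step 13

Assumption: the centre written [C@] is C11' with S configuration (the same spatial arrangement as (S)-linalool). Geraniol, 5-(trimethylsilyl)pent-4-yn-1-ol and 2,6-dimethylhydroquinone are taken as commercial.

Step 1
Reactants: 1 geraniol
Product: 2 (2S,3S)-2,3-epoxygeraniol
Conditions: Ti(OiPr)4 (5 mol %), L-(+)-diethyl tartrate (7 mol %), t-BuOOH (1.5 equiv), 4 Å MS, CH2Cl2, −20 °C
Reagents that add atoms: tert-butyl hydroperoxide, CC(C)(C)OO
Why: Katsuki–Sharpless asymmetric epoxidation is directed by the allylic hydroxyl, so only C2=C3 reacts, and L-(+)-tartrate delivers oxygen to the face that gives the (2S,3S)-epoxide, whose quaternary C3–O bond becomes the C11' carbinol of the target.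

Step 2
Reactants: 2 (2S,3S)-2,3-epoxygeraniol
Product: 3 (2R,3S)-1-chloro-2,3-epoxy-3,7-dimethyloct-6-ene (same spatial arrangement as 2)
Conditions: PPh3 (1.3 equiv), CCl4, NaHCO3 (buffer), reflux
Reagents that add atoms: carbon tetrachloride, ClC(Cl)(Cl)Cl
Why: Appel chlorination replaces the primary hydroxyl under essentially neutral conditions without touching either epoxide C–O bond, so both centres keep their spatial arrangement.

Step 3
Reactants: 3 epoxy chloride
Product: 4 (S)-3,7-dimethyloct-6-en-1-yn-3-ol
Conditions: n-BuLi (3.3 equiv), THF, −78 to −30 °C; aq. NH4Cl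
Reagents that add atoms: none
Why: In this base-induced double elimination of a 2,3-epoxy chloride to a propargylic alcohol, deprotonation at the CHCl carbon opens the C2–O bond and loss of HCl gives the alkyne, while the C3–O bond stays intact and the S configuration is retained.

Step 4
Reactants: 5 5-(trimethylsilyl)pent-4-yn-1-ol
Product: 7 ethyl (E)-2-methyl-7-(trimethylsilyl)hept-2-en-6-ynoate, via 5-(trimethylsilyl)pent-4-ynal 6 (not isolated)
Conditions: TEMPO (10 mol %), PhI(OAc)2 (1.1 equiv), CH2Cl2, rt; then Ph3P=C(CH3)CO2Et (1.5 equiv), rt to 40 °C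
Reagents that add atoms: ethyl 2-(triphenylphosphoranylidene)propanoate, CCOC(=O)C(C)=P(c1ccccc1)(c1ccccc1)c1ccccc1
Why: The nitroxyl oxidation stops at the aldehyde, which the stabilised ylide traps in the same flask (tandem oxidation–Wittig olefination), and this should strongly favour the E trisubstituted enoate and avoids handling the volatile aldehyde.

Step 5
Reactants: 7 enoate
Product: 8 (E)-2-methyl-7-(trimethylsilyl)hept-2-en-6-yn-1-ol
Conditions: i-Bu2AlH (2.3 equiv), CH2Cl2, −78 °C; aq. potassium sodium tartrate
Reagents that add atoms: none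
Why: 1,2-Reduction of the enoate with i-Bu2AlH at low temperature gives the allylic alcohol without touching the silylalkyne or the alkene geometry.

Step 6
Reactants: 8 allylic alcohol
Product: 9 (E)-7-bromo-6-methyl-1-(trimethylsilyl)hept-5-en-1-yne
Conditions: CBr4 (1.2 equiv), PPh3 (1.25 equiv), CH2Cl2, 0 °C
Reagents that add atoms: carbon tetrabromide, BrC(Br)(Br)Br
Why: Appel bromination converts the primary allylic alcohol into the bromide by SN2 displacement, without allylic transposition or erosion of the E geometry.

Step 7
Reactants: 4 (S)-alkynol, 9 allylic bromide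
Product: 11 (6S,10E)-2,6,10-trimethyl-15-(trimethylsilyl)pentadeca-2,10-diene-7,14-diyn-6-ol, via bis(bromomagnesium) alkoxide-acetylide 10 (not isolated)
Conditions: 4, EtMgBr (2.1 equiv), THF, 0 to 40 °C; CuCl (10 mol %); then 9, THF, 50 °C; aq. NH4Cl
Reagents that add atoms: none
Why: In this copper-catalysed SN2 allylation of an alkynyl Grignard reagent, two equivalents of EtMgBr mask the hydroxyl as its alkoxide and metalate the alkyne C–H, the primary carbon of 9 is attacked in preference to the substituted gamma carbon, and the C-silyl group keeps the second alkyne silent.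

Step 8
Reactants: 11 skipped enynol
Product: 12 (6S,7E,10E)-2,6,10-trimethyl-15-(trimethylsilyl)pentadeca-2,7,10-trien-14-yn-6-ol
Conditions: NaAlH2(OCH2CH2OMe)2 (3 equiv), THF, 0 °C to rt; aq. potassium sodium tartrate
Reagents that add atoms: none
Why: Hydroxyl-directed trans-hydroalumination of the propargylic alcohol followed by protonolysis should give only the E C9'=C10' alkene, while the undirected silylalkyne and the trisubstituted alkenes are left alone.

Step 9
Reactants: 12 silylated trienynol
Product: 13 (6S,7E,10E)-2,6,10-trimethylpentadeca-2,7,10-trien-14-yn-6-ol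
Conditions: K2CO3 (0.3 equiv), MeOH, rt
Reagents that add atoms: none
Why: Carbonate-catalysed methanolysis is selective for the C(sp)–Si bond and frees the terminal alkyne needed for carbometalation.

Step 10
Reactants: 13 trienynol
Product: 14 triethylsilyl ether of 13
Conditions: Et3SiOTf (1.3 equiv), 2,6-lutidine (2 equiv), CH2Cl2, −78 to 0 °C
Reagents that add atoms: triethylsilyl trifluoromethanesulfonate, CC[Si](CC)(CC)OS(=O)(=O)C(F)(F)F
Why: Silylation with the reactive triflate and a hindered base caps the tertiary allylic hydroxyl at low temperature without ionisation, so no O–H group or aluminium alkoxide is present during carbometalation.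

Step 11
Reactants: 15 2,6-dimethylhydroquinone
Product: 16 1,4-bis(tert-butyldimethylsilyloxy)-2,6-dimethylbenzene
Conditions: t-BuMe2SiCl (2.4 equiv), imidazole (5 equiv), DMF, rt
Reagents that add atoms: tert-butyldimethylsilyl chloride, CC(C)(C)[Si](C)(C)Cl
Why: Imidazole-promoted silylation caps both phenols and gives a mirror-symmetric ether whose two methyl groups are equivalent.

Step 12
Reactants: 16 bis-silyl ether
Product: 17 2,5-bis(tert-butyldimethylsilyloxy)-3-methylbenzyl bromide
Conditions: NBS (1.0 equiv), AIBN (5 mol %), PhCF3, reflux
Reagents that add atoms: N-bromosuccinimide, O=C1CCC(=O)N1Br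
Why: Wohl–Ziegler radical bromination, known for O-silylated cresols and 2,6-xylenols, with one equivalent of NBS in a non-polar medium functionalises one of the two equivalent methyl groups, and the flanking silyloxy and methyl groups shield the two ring C–H positions from electrophilic bromination.

Step 13
Reactants: 14 terminal alkyne, 17 benzylic bromide
Product: 19 O11'-triethylsilyl-O1,O4-bis(tert-butyldimethylsilyl) ether of the target, via (E)-alkenyl(dimethyl)alane 18 (not isolated)
Conditions: 14 (1.1 equiv), AlMe3 (2 equiv), Cp2ZrCl2 (0.25 equiv), CH2Cl2, 0 °C to rt; volatiles removed in vacuo; then 17, Pd(PPh3)4 (5 mol %), THF, rt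
Reagents that add atoms: trimethylaluminium, C[Al](C)C
Why: Cp2ZrCl2/AlMe3 adds CH3 and Al in a syn fashion across the only terminal alkyne of 14 (Negishi zirconium-catalysed methylalumination), with CH3 going to the internal carbon C3' and Al to the unhindered terminal carbon C2', which gives the (E)-alkenylalane 18. Zerovalent palladium then inserts into the benzylic C–Br bond of 17, the sp2 carbon moves from aluminium to divalent palladium faster than the remaining methyl groups, and reductive elimination forms C1'–C2' with retention of geometry; the closest known reaction type is the palladium- or nickel-catalysed coupling of carboalumination-derived alkenylalanes with benzylic halides, as applied to polyprenylated hydroquinone ethers. One flask therefore installs the C3' methyl group, fixes the E geometry of the trisubstituted C2'=C3' alkene and joins the C19 chain to C1'. No ring is closed and no stereocentre is created; the alkene geometry is controlled by syn carbometalation followed by stereoretentive transmetalation and reductive elimination, and C11' is a spectator. The step needs chemoselectivity for the alkyne over three alkenes, secured because trisubstituted and 1,2-disubstituted alkenes do not undergo methylalumination, and it needs a substrate free of acidic or easily ionised groups, secured by the three silyl ethers. Because the electrophilic carbon is benzylic and not allylic there is no SN2' or E/Z leakage, the benzylpalladium species has no beta hydrogen, and removing excess AlMe3 before the coupling suppresses methyl transfer.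

Step 14
Reactants: 19 tris-silyl ether
Product: 20 2-[(2E,6E,9E,11S)-11-hydroxy-3,7,11,15-tetramethylhexadeca-2,6,9,14-tetraen-1-yl]-6-methylbenzene-1,4-diol (target)
Conditions: n-Bu4NF/AcOH (1:1, 5 equiv), degassed THF, argon, 0 °C to rt
Reagents that add atoms: none
Why: Fluoride cleaves the two aryl O–Si bonds and the tertiary O–SiEt3 bond in one operation under buffered, non-acidic and oxygen-free conditions, which spares the ionisable tertiary allylic alcohol, its configuration and the air-sensitive hydroquinone.

**Compound list**
1 | geraniol | CC(C)=CCC/C(C)=C/CO | starting material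
2 | (2S,3S)-2,3-epoxygeraniol | CC(C)=CCC[C@]1(C)O[C@H]1CO | intermediate
3 | (2R,3S)-1-chloro-2,3-epoxy-3,7-dimethyloct-6-ene | CC(C)=CCC[C@]1(C)O[C@H]1CCl | intermediate
4 | (S)-3,7-dimethyloct-6-en-1-yn-3-ol | CC(C)=CCC[C@](C)(O)C#C | intermediate
5 | 5-(trimethylsilyl)pent-4-yn-1-ol | C[Si](C)(C)C#CCCCO | starting material
6 | 5-(trimethylsilyl)pent-4-ynal (not isolated) | C[Si](C)(C)C#CCCC=O | intermediate
7 | ethyl (E)-2-methyl-7-(trimethylsilyl)hept-2-en-6-ynoate | CCOC(=O)/C(C)=C/CCC#C[Si](C)(C)C | intermediate
8 | (E)-2-methyl-7-(trimethylsilyl)hept-2-en-6-yn-1-ol | OC/C(C)=C/CCC#C[Si](C)(C)C | intermediate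
9 | (E)-7-bromo-6-methyl-1-(trimethylsilyl)hept-5-en-1-yne | BrC/C(C)=C/CCC#C[Si](C)(C)C | intermediate
10 | bis(bromomagnesium) alkoxide-acetylide of 4 (not isolated) | CC(C)=CCC[C@](C)(O[Mg]Br)C#C[Mg]Br | intermediate
11 | (6S,10E)-2,6,10-trimethyl-15-(trimethylsilyl)pentadeca-2,10-diene-7,14-diyn-6-ol | CC(C)=CCC[C@](C)(O)C#CC/C(C)=C/CCC#C[Si](C)(C)C | intermediate
12 | (6S,7E,10E)-2,6,10-trimethyl-15-(trimethylsilyl)pentadeca-2,7,10-trien-14-yn-6-ol | CC(C)=CCC[C@](C)(O)/C=C/C/C(C)=C/CCC#C[Si](C)(C)C | intermediate
13 | (6S,7E,10E)-2,6,10-trimethylpentadeca-2,7,10-trien-14-yn-6-ol | CC(C)=CCC[C@](C)(O)/C=C/C/C(C)=C/CCC#C | intermediate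
14 | triethylsilyl ether of 13 | CC(C)=CCC[C@](C)(O[Si](CC)(CC)CC)/C=C/C/C(C)=C/CCC#C | intermediate
15 | 2,6-dimethylhydroquinone | Cc1cc(O)cc(C)c1O | starting material
16 | 1,4-bis(tert-butyldimethylsilyloxy)-2,6-dimethylbenzene | Cc1cc(O[Si](C)(C)C(C)(C)C)cc(C)c1O[Si](C)(C)C(C)(C)C | intermediate
17 | 2,5-bis(tert-butyldimethylsilyloxy)-3-methylbenzyl bromide | BrCc1cc(O[Si](C)(C)C(C)(C)C)cc(C)c1O[Si](C)(C)C(C)(C)C | intermediate
18 | (E)-alkenyl(dimethyl)alane from 14 (not isolated) | CC(C)=CCC[C@](C)(O[Si](CC)(CC)CC)/C=C/C/C(C)=C/CC/C(C)=C/[Al](C)C | intermediate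
19 | O11'-triethylsilyl-O1,O4-bis(tert-butyldimethylsilyl) ether of the target | CC(C)=CCC[C@](C)(O[Si](CC)(CC)CC)/C=C/C/C(C)=C/CC/C(C)=C/Cc1cc(O[Si](C)(C)C(C)(C)C)cc(C)c1O[Si](C)(C)C(C)(C)C | intermediate
20 | 2-[(2E,6E,9E,11S)-11-hydroxy-3,7,11,15-tetramethylhexadeca-2,6,9,14-tetraen-1-yl]-6-methylbenzene-1,4-diol | CC(C)=CCC[C@](C)(O)/C=C/C/C(C)=C/CC/C(C)=C/Cc1cc(O)cc(C)c1O | target

**Total steps:** 14.
**Longest linear sequence:** 9 steps (steps 1, 2, 3, 7, 8, 9, 10, 13, 14 from geraniol; the branch from 5 through steps 4, 5, 6 is equally long).

**Steps most likely to fail**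

Risk 1, step 13. Methyl may be transferred from aluminium in place of the alkenyl group. The benzylic bromide may homocouple reductively at palladium. Long contact with Lewis-acidic aluminium residues may erode the silyl ethers.
The fallback separates the two events and reverses the polarity of the union. It sets out from 14 and 17. Alkyne 14 is methylaluminated as before, but alane 18 is quenched with I2 at −30 °C to give the purified (E)-alkenyl iodide F1. Bromide 17 is treated with Zn dust and LiCl in THF to give the benzylzinc bromide F2. Negishi coupling of F1 with F2 under PdCl2(dppf), in a medium free of aluminium, comes back to the route at 19.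

Risk 2, step 12. Electrophilic bromination of the electron-rich ring, a second bromination at the other methyl group, or loss of silyl groups to HBr may compete with the radical chain.
The fallback changes the electronic character of the ring and sets out from 15. Pivaloyl chloride in pyridine gives the 2,6-dimethylhydroquinone dipivalate F3, whose deactivated ring is of the type on which benzylic bromination is routine. NBS with AIBN gives the 2,5-bis(pivaloyloxy)-3-methylbenzyl bromide F4. F4 takes the place of 17 in the coupling with alane 18 and gives the dipivalate triethylsilyl ether F5. LiAlH4 in THF at 0 °C under argon cleaves both aryl esters to the hydroquinone triethylsilyl ether F6. n-Bu4NF then comes back to the route at 20.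

Risk 3, step 7. Attack at the gamma carbon of the allylic bromide, or a base-induced prototropic shift of the skipped enyne to a conjugated vinylallene, may erode the union, and the same shift may occur under the hydride conditions of step 8.
The fallback sets the E alkene before the C8'–C9' bond is made and sets out from 4. Hydrostannation with n-Bu3SnH catalysed by PdCl2(PPh3)2, in which the bulky tertiary carbinol should direct tin to the terminal carbon, gives the (S,E)-alkenylstannane F7. Stille coupling of F7 with 9 (Pd2(dba)3, AsPh3, THF/NMP) comes back to the route at 12 and bypasses steps 7 and 8.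

**Further compounds**
F1 | step 13 | (E)-alkenyl iodide from 14 | CC(C)=CCC[C@](C)(O[Si](CC)(CC)CC)/C=C/C/C(C)=C/CC/C(C)=C/I
F2 | step 13 | 2,5-bis(tert-butyldimethylsilyloxy)-3-methylbenzylzinc bromide | Br[Zn]Cc1cc(O[Si](C)(C)C(C)(C)C)cc(C)c1O[Si](C)(C)C(C)(C)C
F3 | step 12 | 2,6-dimethylhydroquinone dipivalate | Cc1cc(OC(=O)C(C)(C)C)cc(C)c1OC(=O)C(C)(C)C
F4 | step 12 | 2,5-bis(pivaloyloxy)-3-methylbenzyl bromide | BrCc1cc(OC(=O)C(C)(C)C)cc(C)c1OC(=O)C(C)(C)C
F5 | step 12 | dipivalate triethylsilyl ether of the target | CC(C)=CCC[C@](C)(O[Si](CC)(CC)CC)/C=C/C/C(C)=C/CC/C(C)=C/Cc1cc(OC(=O)C(C)(C)C)cc(C)c1OC(=O)C(C)(C)C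
F6 | step 12 | O11'-triethylsilyl ether of the target | CC(C)=CCC[C@](C)(O[Si](CC)(CC)CC)/C=C/C/C(C)=C/CC/C(C)=C/Cc1cc(O)cc(C)c1O
F7 | step 7 | (S,E)-3,7-dimethyl-1-(tributylstannyl)octa-1,6-dien-3-ol | CC(C)=CCC[C@](C)(O)/C=C/[Sn](CCCC)(CCCC)CCCC
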